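## Retrosynthetic overview

- **Feature.** C13 and C20 are methylenes joining the ring-B carbons C12 and C21 to the ketone α-carbons C14 and C18. The seven-membered ring C12–C13–C14–C16–C18–C20–C21 is therefore a 1,2-dimethylenecyclohexane (diene 19, C13=C12–C21=C20) capped by the oxyallyl unit C14–C16(=O)–C18 of chloro ketone 35. Their (4+3) union forms C13–C14 and C18–C20 and gives bicyclo[4.3.1]decenone 37.
- **Cage.** From 37, hydrogen-atom transfer to C21 and transannular C12–C25 bonding close the five-membered ring C12–C21–C20–C18–C25 and the bicyclo[2.2.2]octane. Protonation at C30 and desilylation finish the route.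
- **Diene 19.** C12–C21 by palladium-catalysed reductive cyclisation of 1,7-diyne 18; C22 by methyl addition to ynone 16; δ-lactone by Grignard addition and lactonisation; C9 by cinchona-catalysed Michael addition to acrolein.
- **Chloro ketone 35.** Six-membered ring by Diels–Alder reaction of siloxydiene 32 with (S)-sulfinyl butenolide 27, which sets C31; chlorination of the enol silane at C14; sulfoxide elimination to restore the butenolide.
- **Ring order.** δ-Lactone, then ring B; butenolide, then cyclohexanone; cycloheptenone (step 19); five-membered ring and cage (step 20).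

Key step: step 19

Remark: atom labels C1–O32 follow the order of the atoms in the target SMILES; the sense of induction of the catalyst in step 2 and of the sulfoxide in step 16 is assumed to follow the usual models, the pseudo-enantiomeric catalyst or the antipodal sulfinate being used otherwise.

## Route

Step 1
Reactants: 1 tert-butyl 3-oxobutanoate; 2 (4-bromobut-1-yn-1-yl)trimethylsilane
Product: 3 tert-butyl 2-acetyl-6-(trimethylsilyl)hex-5-ynoate (racemic)
Conditions: K2CO3, NaI (cat.), acetone, 55 °C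
Reagents that add atoms: none
Why: Acetoacetic ester C-alkylation by the primary halide (iodide formed in situ); the bulky tert-butyl ester and a slight excess of 1 should limit dialkylation.

Step 2
Reactants: 3 tert-butyl 2-acetyl-6-(trimethylsilyl)hex-5-ynoate; 4 acrolein
Product: 5 tert-butyl (2R)-2-acetyl-2-(3-oxopropyl)-6-(trimethylsilyl)hex-5-ynoate
Conditions: 9-O-benzylcupreidine (10 mol%), CH2Cl2, −24 °C
Reagents that add atoms: none
Why: Bifunctional cinchona-catalysed Michael addition of an α-substituted β-keto ester to acrolein creates the quaternary centre C9, the 6'-OH/quinuclidine catalyst holding enol and enal so that one enol face is attacked to give (R).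

Step 3
Reactants: 5 tert-butyl (2R)-2-acetyl-2-(3-oxopropyl)-6-(trimethylsilyl)hex-5-ynoate
Product: 6 (4R)-4-acetyl-4-(tert-butoxycarbonyl)-8-(trimethylsilyl)oct-7-ynoic acid
Conditions: NaClO2, NaH2PO4, 2-methylbut-2-ene, t-BuOH/H2O, 0 °C → rt
Reagents that add atoms: sodium chlorite NaClO2, [Na+].[O-]Cl=O
Why: Pinnick oxidation converts only the aldehyde; ketone, ester and silylalkyne are inert and C9 bears no hydrogen.

Step 4
Reactants: 6 (4R)-4-acetyl-4-(tert-butoxycarbonyl)-8-(trimethylsilyl)oct-7-ynoic acid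
Product: 8 tert-butyl (3R)-2,2-dimethyl-6-oxo-3-[4-(trimethylsilyl)but-3-yn-1-yl]oxane-3-carboxylate, via hydroxy acid 7 (not isolated)
Conditions: MeMgBr (3.2 equiv), THF, −78 → −20 °C; aq. NH4Cl then 1 M HCl; PPTS (cat.), toluene, 60 °C
Reagents that add atoms: methylmagnesium bromide, C[Mg]Br
Why: Grignard 1,2-addition to the methyl ketone (the carboxylate and the hindered tert-butyl ester do not react at low temperature) gives the C2 carbinol, which closes the six-membered lactone onto C5 under mild acid.

Step 5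
Reactants: 8 tert-butyl (3R)-2,2-dimethyl-6-oxo-3-[4-(trimethylsilyl)but-3-yn-1-yl]oxane-3-carboxylate
Product: 12 tert-butyl (3R)-2,2-dimethyl-6-oxo-3-[4-(trimethylsilyl)but-3-yn-1-yl]-3,6-dihydro-2H-pyran-3-carboxylate, via lithium enolate 9 (not isolated), via selenide 10 (not isolated), via selenoxide 11 (not isolated)
Conditions: LiN(iPr)2, THF, −78 °C; PhSeBr, −78 °C; then 30% H2O2, pyridine, CH2Cl2, 0 °C → rt
Reagents that add atoms: none
Why: α-Selenenylation and selenoxide syn-elimination; C7 is the only enolisable position and the only β-hydrogens are on C8, so the C7=C8 alkene of the lactone results.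

Step 6
Reactants: 12 tert-butyl (3R)-2,2-dimethyl-6-oxo-3-[4-(trimethylsilyl)but-3-yn-1-yl]-3,6-dihydro-2H-pyran-3-carboxylate
Product: 13 (3R)-2,2-dimethyl-6-oxo-3-[4-(trimethylsilyl)but-3-yn-1-yl]-3,6-dihydro-2H-pyran-3-carboxylic acid
Conditions: CF3CO2H/CH2Cl2 (1:4), 0 °C → rt
Reagents that add atoms: none
Why: Acidolysis of the tert-butyl ester; the lactone C2–O bond, flanked by the acceptor-substituted quaternary C9, ionises far more slowly and would re-close in any case.

Step 7
Reactants: 13 (3R)-2,2-dimethyl-6-oxo-3-[4-(trimethylsilyl)but-3-yn-1-yl]-3,6-dihydro-2H-pyran-3-carboxylic acid; 14 ethynyltrimethylsilane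
Product: 16 (5R)-6,6-dimethyl-5-[4-(trimethylsilyl)but-3-yn-1-yl]-5-[3-(trimethylsilyl)prop-2-ynoyl]-5,6-dihydro-2H-pyran-2-one, via acid chloride 15 (not isolated)
Conditions: (COCl)2, DMF (cat.), CH2Cl2, 0 °C → rt, concentrate; then 14, PdCl2(PPh3)2 (2 mol%), CuI (4 mol%), Et3N, THF, rt
Reagents that add atoms: none
Why: Acid chloride formation and acyl Sonogashira coupling give the ynone (C22 ketone, C21≡C20) without touching the lactone, as known for pivaloyl-type chlorides.

Step 8
Reactants: 16 (5R)-6,6-dimethyl-5-[4-(trimethylsilyl)but-3-yn-1-yl]-5-[3-(trimethylsilyl)prop-2-ynoyl]-5,6-dihydro-2H-pyran-2-one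
Product: 17 (5S)-5-[(2S)-2-hydroxy-4-(trimethylsilyl)but-3-yn-2-yl]-6,6-dimethyl-5-[4-(trimethylsilyl)but-3-yn-1-yl]-5,6-dihydro-2H-pyran-2-one
Conditions: MeMgBr (1.2 equiv), THF, −78 °C; aq. NH4Cl at −78 °C
Reagents that add atoms: methylmagnesium bromide, C[Mg]Br
Why: Grignard 1,2-addition to the very electrophilic ynone outruns attack on the lactone; C22 is set by Felkin–Anh addition anti to the fully substituted lactone carbon C2, with the carbonyl oxygen beside the C10 methylene and the slim alkynyl group over C8, which should place the hydroxyl on the C8 side and the methyl on the C2 side (epimer removed by chromatography).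

Step 9
Reactants: 17 (5S)-5-[(2S)-2-hydroxy-4-(trimethylsilyl)but-3-yn-2-yl]-6,6-dimethyl-5-[4-(trimethylsilyl)but-3-yn-1-yl]-5,6-dihydro-2H-pyran-2-one
Product: 18 (5S)-5-(but-3-yn-1-yl)-5-[(2R)-2-hydroxybut-3-yn-2-yl]-6,6-dimethyl-5,6-dihydro-2H-pyran-2-one
Conditions: Bu4NF (2.2 equiv), AcOH (2.2 equiv), THF, 0 °C
Reagents that add atoms: none
Why: Fluoride cleavage of both C(sp)–Si bonds; acetic acid buffering keeps the C22 alkoxide from opening or transposing the lactone.

Step 10
Reactants: 18 (5S)-5-(but-3-yn-1-yl)-5-[(2R)-2-hydroxybut-3-yn-2-yl]-6,6-dimethyl-5,6-dihydro-2H-pyran-2-one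
Product: 19 (6S,7R)-7-hydroxy-1,1,7-trimethyl-8,9-dimethylidene-2-oxaspiro[5.5]undec-4-en-3-one
Conditions: Pd2(dba)3·CHCl3 (2.5 mol%), P(o-tol)3 (10 mol%), AcOH (2 equiv), Et3SiH (5 equiv), benzene, rt
Reagents that add atoms: none
Why: Trost reductive cyclisation of a 1,7-diyne: the Pd–H formed from zerovalent palladium and acetic acid hydropalladates one terminal alkyne, 6-exo carbopalladation of the other forms C12–C21 and the silane reduces the vinylpalladium, giving the 1,2-dimethylenecyclohexane with no stereocentre touched.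

Step 11
Reactants: 20 furan-2(5H)-one
Product: 22 3-bromofuran-2(5H)-one, via dibromide 21 (not isolated)
Conditions: Br2, CH2Cl2, 0 °C → rt; then Et3N, 0 °C
Reagents that add atoms: bromine, BrBr
Why: Bromine addition to the butenolide alkene and E1cB loss of HBr through the acidic α-hydrogen give the α-bromo butenolide.

Step 12
Reactants: 22 3-bromofuran-2(5H)-one
Product: 23 [(3-bromofuran-2-yl)oxy]tri(propan-2-yl)silane
Conditions: iPr3SiOTf, Et3N, CH2Cl2, 0 °C
Reagents that add atoms: triisopropylsilyl trifluoromethanesulfonate, CC(C)[Si](OS(=O)(=O)C(F)(F)F)(C(C)C)C(C)C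
Why: γ-Deprotonation and O-silylation of the butenolide give the aromatic 2-silyloxyfuran, the usual silyl ketene acetal form of a butenolide.

Step 13
Reactants: 23 [(3-bromofuran-2-yl)oxy]tri(propan-2-yl)silane; 24 (1R,2S,5R)-menthyl (S)-4-methylbenzenesulfinate
Product: 27 (S)-3-(4-methylbenzenesulfinyl)furan-2(5H)-one, via lithiofuran 25 (not isolated), via silyloxyfuran sulfoxide 26 (not isolated)
Conditions: n-BuLi, THF, −78 °C; 24, −78 °C; then 1 M HCl, THF, 0 °C
Reagents that add atoms: none
Why: Bromine–lithium exchange and Andersen sulfoxide synthesis (substitution at sulfur with inversion) fix the sulfur configuration as (S); acid hydrolysis of the silyl ketene acetal returns the conjugated butenolide.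

Step 14
Reactants: 28 pentan-3-one; 29 ethyl formate
Product: 31 (E)-1-[(tert-butyldimethylsilyl)oxy]-2-methylpent-1-en-3-one, via sodium enolate 30 (not isolated)
Conditions: NaH, THF, 0 °C → rt; then t-BuMe2SiCl, THF/DMF, 0 °C
Reagents that add atoms: tert-butyldimethylsilyl chloride, CC(C)(C)[Si](C)(C)Cl
Why: Claisen formylation of the ketone and O-silylation of the hydroxymethylene ketone give the β-silyloxy enone, the (E) isomer being the less strained one.

Step 15
Reactants: 31 (E)-1-[(tert-butyldimethylsilyl)oxy]-2-methylpent-1-en-3-one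
Product: 32 (1E,3Z)-1-[(tert-butyldimethylsilyl)oxy]-2-methyl-3-[(trimethylsilyl)oxy]penta-1,3-diene
Conditions: Me3SiOTf, Et3N, Et2O, 0 °C
Reagents that add atoms: trimethylsilyl trifluoromethanesulfonate, C[Si](C)(C)OS(=O)(=O)C(F)(F)F
Why: Soft enolisation of the ethyl ketone gives the (Z)-enol silane, as in the preparation of Danishefsky-type dienes.

Step 16
Reactants: 32 (1E,3Z)-1-[(tert-butyldimethylsilyl)oxy]-2-methyl-3-[(trimethylsilyl)oxy]penta-1,3-diene; 27 (S)-3-(4-methylbenzenesulfinyl)furan-2(5H)-one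
Product: 33 cis-fused adduct 7-[(tert-butyldimethylsilyl)oxy]-4,6-dimethyl-7a-[(S)-4-methylbenzenesulfinyl]-5-[(trimethylsilyl)oxy]-3a,4,7,7a-tetrahydro-2-benzofuran-1(3H)-one (7-silyloxy and 4-methyl cis to the lactone ring, sulfinyl trans to the 7-silyloxy group)
Conditions: toluene, 25 → 40 °C, no Lewis acid; crude product used directly
Reagents that add atoms: none
Why: Diels–Alder reaction of a 1,3-dioxygenated diene with an α-sulfinyl butenolide: the nucleophilic terminus C18 bonds to the β-carbon C25 and C31 to C30; endo addition (lactone under the diene) on the sulfur lone-pair face of the S=O/C=C s-cis conformer, anti to the p-tolyl group, sets C31 (R in 35), while C25 and C30 are erased in step 18.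

Step 17
Reactants: 33 Diels–Alder adduct
Product: 34 6-chloro-7-[(tert-butyldimethylsilyl)oxy]-4,6-dimethyl-7a-[(S)-4-methylbenzenesulfinyl]hexahydro-2-benzofuran-1,5-dione (ring configuration as in 33, C6 epimers)
Conditions: N-chlorosuccinimide, THF, 0 °C
Reagents that add atoms: N-chlorosuccinimide, O=C1CCC(=O)N1Cl
Why: Electrophilic chlorination of the enol silane occurs only at its nucleophilic carbon C14, which places chlorine regiospecifically and blocks aromatisation; the C14 configuration is irrelevant later.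

Step 18
Reactants: 34 chloro ketone sulfoxide
Product: 35 (7R)-7-[(tert-butyldimethylsilyl)oxy]-6-chloro-4,6-dimethyl-6,7-dihydro-2-benzofuran-1,5(3H,4H)-dione (C6 epimers; C4 as formed but labile; both centres are erased in step 19)
Conditions: NaHCO3 (solid), toluene, 80 °C
Reagents that add atoms: none
Why: Thermal syn-elimination of the α-carbonyl sulfoxide with the cis hydrogen on C25 restores the C25=C30 butenolide; elimination toward the oxygen-bearing C31 is the disfavoured direction for sulfoxides.

Step 19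
Reactants: 19 (6S,7R)-7-hydroxy-1,1,7-trimethyl-8,9-dimethylidene-2-oxaspiro[5.5]undec-4-en-3-one; 35 (7R)-7-[(tert-butyldimethylsilyl)oxy]-6-chloro-4,6-dimethyl-6,7-dihydro-2-benzofuran-1,5(3H,4H)-dione
Product: 37 (4+3) adduct, the bicyclo[4.3.1]decenone in which C13–C14 and C18–C20 are bonded, C12=C21 is the ring-B tetrasubstituted alkene and C14–C16(=O)–C18 is bridged by C31(OSi)–C30=C25 of the butenolide, via oxyallyl cation 36 (not isolated)
Conditions: 19 (1 equiv), 35 (1.5 equiv), Na2CO3 (2 equiv), (CF3)2CHOH, 0 °C → rt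
Reagents that add atoms: none
Why: Carbonate-assisted enolisation of 35 toward C18 and loss of chloride from C14 in the ionising, weakly nucleophilic fluoro alcohol give the 2-oxyallyl cation 36, which adds across the s-cis-locked exocyclic diene of 19 in a concerted-asynchronous or stepwise cationic (4+3) cycloaddition, the Föhlisch-type reaction of cyclic α-halo ketones with 1,3-dienes. The cycloheptenone ring C12–C13–C14–C16–C18–C20–C21 is closed by intermolecular (4+3) annulation with both bonds formed on one face of the six-membered cation, so C14 and C18 become quaternary together and C31–C30=C25 becomes the three-atom bridge. Both new centres are controlled by C31: allylic strain from the in-plane C15 methyl and the butenolide carbonyl holds the silyloxy group pseudo-axial, and the diene bonds to the opposite face. The step needs this facial sense and the regiochemistry C13 to C14; the first bond is expected between the non-conjugated, more electrophilic terminus C14 and the diene terminus C13, whose attack leaves the allyl cation centred on C12, remote from the C22 oxygen, and the bulkier C14/C31 flank also avoids the C22 carbinol side. The in-plane C31–H overlaps poorly with the cationic p-orbital, which should slow proton loss toward the phenol.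

Step 20
Reactants: 37 (4+3) adduct
Product: 38 31-O-(tert-butyldimethylsilyl) ether of the target (C12–C25 bonded, H on C21 and C30)
Conditions: Fe(acac)3 (0.5 equiv), PhSiH3 (3 equiv), EtOH/(CH2OH)2 (5:1), 60 °C, degassed
Reagents that add atoms: none
Why: Iron-hydride hydrogen-atom transfer (Baran reductive olefin coupling run intramolecularly) delivers H to C21 from the exposed convex face, the tertiary C12 radical adds transannularly (5-exo) to C25 of the butenolide on the only face it can reach, fixing C12 and C25, and the C30 radical is reduced to the enolate and protonated by ethanol anti to the C31 silyloxy group; a radical formed at C21 instead has no productive partner and should revert.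

Step 21
Reactants: 38 31-O-silyl ether of the target
Product: 39 CNP0360620.2
Conditions: HF·pyridine, THF, 0 °C → rt
Reagents that add atoms: none
Why: Acidic fluoride desilylation frees the C31 hydroxyl without the base that could epimerise C30 or trigger β-elimination or translactonisation.

## Compound list

1 | tert-butyl 3-oxobutanoate | CC(=O)CC(=O)OC(C)(C)C | starting material
2 | (4-bromobut-1-yn-1-yl)trimethylsilane | C[Si](C)(C)C#CCCBr | starting material
3 | tert-butyl 2-acetyl-6-(trimethylsilyl)hex-5-ynoate (racemic) | CC(=O)C(CCC#C[Si](C)(C)C)C(=O)OC(C)(C)C | intermediate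
4 | acrolein | C=CC=O | starting material
5 | tert-butyl (2R)-2-acetyl-2-(3-oxopropyl)-6-(trimethylsilyl)hex-5-ynoate | CC(=O)[C@](CCC=O)(CCC#C[Si](C)(C)C)C(=O)OC(C)(C)C | intermediate
6 | (4R)-4-acetyl-4-(tert-butoxycarbonyl)-8-(trimethylsilyl)oct-7-ynoic acid | CC(=O)[C@](CCC(=O)O)(CCC#C[Si](C)(C)C)C(=O)OC(C)(C)C | intermediate
7 | (4R)-4-(tert-butoxycarbonyl)-5-hydroxy-5-methyl-4-[4-(trimethylsilyl)but-3-yn-1-yl]hexanoic acid | CC(C)(O)[C@](CCC(=O)O)(CCC#C[Si](C)(C)C)C(=O)OC(C)(C)C | intermediate
8 | tert-butyl (3R)-2,2-dimethyl-6-oxo-3-[4-(trimethylsilyl)but-3-yn-1-yl]oxane-3-carboxylate | CC1(C)OC(=O)CC[C@@]1(CCC#C[Si](C)(C)C)C(=O)OC(C)(C)C | intermediate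
9 | lithium enolate of 8 | [Li+].CC1(C)OC([O-])=CC[C@@]1(CCC#C[Si](C)(C)C)C(=O)OC(C)(C)C | intermediate
10 | 5-(phenylselanyl) derivative of 8 (C5 epimers) | CC1(C)OC(=O)C([Se]c2ccccc2)C[C@@]1(CCC#C[Si](C)(C)C)C(=O)OC(C)(C)C | intermediate
11 | selenoxide of 10 | CC1(C)OC(=O)C([Se](=O)c2ccccc2)C[C@@]1(CCC#C[Si](C)(C)C)C(=O)OC(C)(C)C | intermediate
12 | tert-butyl (3R)-2,2-dimethyl-6-oxo-3-[4-(trimethylsilyl)but-3-yn-1-yl]-3,6-dihydro-2H-pyran-3-carboxylate | CC1(C)OC(=O)C=C[C@@]1(CCC#C[Si](C)(C)C)C(=O)OC(C)(C)C | intermediate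
13 | (3R)-2,2-dimethyl-6-oxo-3-[4-(trimethylsilyl)but-3-yn-1-yl]-3,6-dihydro-2H-pyran-3-carboxylic acid | CC1(C)OC(=O)C=C[C@@]1(CCC#C[Si](C)(C)C)C(=O)O | intermediate
14 | ethynyltrimethylsilane | C#C[Si](C)(C)C | starting material
15 | acid chloride of 13 | CC1(C)OC(=O)C=C[C@@]1(CCC#C[Si](C)(C)C)C(=O)Cl | intermediate
16 | (5R)-6,6-dimethyl-5-[4-(trimethylsilyl)but-3-yn-1-yl]-5-[3-(trimethylsilyl)prop-2-ynoyl]-5,6-dihydro-2H-pyran-2-one | CC1(C)OC(=O)C=C[C@@]1(CCC#C[Si](C)(C)C)C(=O)C#C[Si](C)(C)C | intermediate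
17 | (5S)-5-[(2S)-2-hydroxy-4-(trimethylsilyl)but-3-yn-2-yl]-6,6-dimethyl-5-[4-(trimethylsilyl)but-3-yn-1-yl]-5,6-dihydro-2H-pyran-2-one | CC1(C)OC(=O)C=C[C@@]1(CCC#C[Si](C)(C)C)[C@](C)(O)C#C[Si](C)(C)C | intermediate
18 | (5S)-5-(but-3-yn-1-yl)-5-[(2R)-2-hydroxybut-3-yn-2-yl]-6,6-dimethyl-5,6-dihydro-2H-pyran-2-one | CC1(C)OC(=O)C=C[C@@]1(CCC#C)[C@](C)(O)C#C | intermediate
19 | (6S,7R)-7-hydroxy-1,1,7-trimethyl-8,9-dimethylidene-2-oxaspiro[5.5]undec-4-en-3-one | CC1(C)OC(=O)C=C[C@]12CCC(=C)C(=C)[C@@]2(C)O | intermediate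
20 | furan-2(5H)-one | O=C1OCC=C1 | starting material
21 | 3,4-dibromodihydrofuran-2(3H)-one (racemic) | O=C1OCC(Br)C1Br | intermediate
22 | 3-bromofuran-2(5H)-one | O=C1OCC=C1Br | intermediate
23 | [(3-bromofuran-2-yl)oxy]tri(propan-2-yl)silane | CC(C)[Si](Oc1occc1Br)(C(C)C)C(C)C | intermediate
24 | (1R,2S,5R)-menthyl (S)-4-methylbenzenesulfinate | Cc1ccc(cc1)[S@@](=O)O[C@@H]1C[C@H](C)CC[C@H]1C(C)C | starting material
25 | 3-lithio-2-[tri(propan-2-yl)silyloxy]furan | [Li]c1ccoc1O[Si](C(C)C)(C(C)C)C(C)C | intermediate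
26 | (S)-3-(4-methylbenzenesulfinyl)-2-[tri(propan-2-yl)silyloxy]furan | CC(C)[Si](Oc1occc1[S@@](=O)c1ccc(C)cc1)(C(C)C)C(C)C | intermediate
27 | (S)-3-(4-methylbenzenesulfinyl)furan-2(5H)-one | O=C1OCC=C1[S@@](=O)c1ccc(C)cc1 | intermediate
28 | pentan-3-one | CCC(=O)CC | starting material
29 | ethyl formate | CCOC=O | starting material
30 | sodium 2-methyl-3-oxopent-1-en-1-olate | [Na+].CCC(=O)C(C)=C[O-] | intermediate
31 | (E)-1-[(tert-butyldimethylsilyl)oxy]-2-methylpent-1-en-3-one | CCC(=O)/C(C)=C/O[Si](C)(C)C(C)(C)C | intermediate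
32 | (1E,3Z)-1-[(tert-butyldimethylsilyl)oxy]-2-methyl-3-[(trimethylsilyl)oxy]penta-1,3-diene | C/C=C(O[Si](C)(C)C)/C(C)=C/O[Si](C)(C)C(C)(C)C | intermediate
33 | Diels–Alder adduct, 7-silyloxy-4,6-dimethyl-7a-[(S)-p-tolylsulfinyl]-5-(trimethylsilyloxy)-3a,4,7,7a-tetrahydro-2-benzofuran-1(3H)-one | C[C@@H]1C(O[Si](C)(C)C)=C(C)[C@H](O[Si](C)(C)C(C)(C)C)[C@]2([S@@](=O)c3ccc(C)cc3)C(=O)OC[C@H]12 | intermediate
34 | 6-chloro-7-silyloxy-4,6-dimethyl-7a-[(S)-p-tolylsulfinyl]hexahydro-2-benzofuran-1,5-dione (C6 epimers) | C[C@@H]1C(=O)C(C)(Cl)[C@H](O[Si](C)(C)C(C)(C)C)[C@]2([S@@](=O)c3ccc(C)cc3)C(=O)OC[C@H]12 | intermediate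
35 | (7R)-7-[(tert-butyldimethylsilyl)oxy]-6-chloro-4,6-dimethyl-6,7-dihydro-2-benzofuran-1,5(3H,4H)-dione (C4 and C6 not defined) | CC1(Cl)C(=O)C(C)C2=C(C(=O)OC2)[C@H]1O[Si](C)(C)C(C)(C)C | intermediate
36 | 2-oxyallyl cation (zwitterion) from 35 | CC1=C([O-])[C+](C)[C@H](O[Si](C)(C)C(C)(C)C)C2=C1COC2=O | intermediate
37 | (4+3) adduct, bicyclo[4.3.1]decenone with C12=C21 alkene | CC1(C)OC(=O)C=C[C@]12CCC3=C(C[C@@]4(C)C(=O)[C@@](C)(C3)[C@H](O[Si](C)(C)C(C)(C)C)C5=C4COC5=O)[C@@]2(C)O | intermediate
38 | 31-O-(tert-butyldimethylsilyl) ether of the target | CC1(C)OC(=O)C=C[C@]12CC[C@]13C[C@]4(C)C(=O)[C@](C)(C[C@H]1[C@@]2(C)O)[C@]31COC(=O)[C@H]1[C@H]4O[Si](C)(C)C(C)(C)C | intermediate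
39 | CNP0360620.2 | CC1(C)OC(=O)C=C[C@]12CC[C@]13C[C@]4(C)C(=O)[C@](C)(C[C@H]1[C@@]2(C)O)[C@]31COC(=O)[C@H]1[C@H]4O | target

## Step count and risks

Total step count: 21. Longest linear sequence: 13 steps (steps 1–10, then 19–21).

**Step 19.** The oxyallyl cation may lose the C31 proton and aromatise to the phthalide phenol, the chloro ketone may undergo base-induced HCl loss or Favorskii contraction, the solvent may capture the cation, and the union may occur with the wrong regiochemistry or syn to the silyloxy group. Fallback, a base-free Lewis-acid route to the same cation: from 35, Me3SiOTf/Et3N in CH2Cl2 at −78 °C gives the 2-silyloxyallyl chloride, the trimethylsilyl dienol ether of 35 F1 (C18 is the only enolisable position). Ionisation of F1 with AgO2CCF3 in CH2Cl2/MeNO2 at −78 °C in the presence of 19 (silver-promoted (4+3) of 2-siloxyallyl halides) returns to 37.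

**Step 20.** The hydrogen atom may go to C12 instead of C21 or to the concave face, the alkene may simply be reduced, the δ-lactone alkene may be reduced, the C30 enolate may expel the silyloxy group, or C30 may be protonated from the wrong face. Fallback, radical generation from a halide: from 37, Markovnikov addition of HCl (HCl in dioxane, CH2Cl2, −40 °C; cation at C12, remote from the C22 oxygen) gives the C12 tertiary chloride F2. Bu3SnH/AIBN in benzene at 80 °C then forms the C12 radical, which cyclises onto C25, and the C30 radical takes hydrogen from the stannane anti to the silyloxy group, returning to 38.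

**Step 8.** The acyclic 1,2-induction may be weak or of the opposite sense, and the tertiary alkoxide may transpose the lactone. Fallback, setting C22 on the formed ring B:
- From 16, NaBH4/CeCl3 in MeOH at −78 °C gives the secondary propargylic alcohol F3 (C22 epimers).
- Bu4NF/AcOH gives the diyne alcohol F4.
- Reductive cyclisation as in step 10 gives the dienol F5.
- MnO2 in CH2Cl2 at 0 °C gives the dienone F6, used at once because 2-acyl dienes dimerise.
- MeMgBr/CeCl3 in THF at −78 °C adds to F6 anti to the pseudo-axial C8 of the spiro lactone (axial attack, bulky C2 equatorial), placing methyl cis to C2, and returns to 19.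

## Further compounds

F1 | step 19 | trimethylsilyl dienol ether of 35 (2-silyloxyallyl chloride) | CC1(Cl)C(O[Si](C)(C)C)=C(C)C2=C(C(=O)OC2)[C@H]1O[Si](C)(C)C(C)(C)C
F2 | step 20 | C12 tertiary chloride of 37 with H on C21 | CC1(C)OC(=O)C=C[C@]12CCC3(Cl)[C@@H](C[C@@]4(C)C(=O)[C@@](C)(C3)[C@H](O[Si](C)(C)C(C)(C)C)C5=C4COC5=O)[C@@]2(C)O
F3 | step 8 | 5-[1-hydroxy-3-(trimethylsilyl)prop-2-yn-1-yl] analogue of 16 (C9 as in 16, C22 epimers) | CC1(C)OC(=O)C=C[C@@]1(CCC#C[Si](C)(C)C)C(O)C#C[Si](C)(C)C
F4 | step 8 | 5-(but-3-yn-1-yl)-5-(1-hydroxyprop-2-yn-1-yl)-6,6-dimethyl-5,6-dihydro-2H-pyran-2-one | CC1(C)OC(=O)C=C[C@@]1(CCC#C)C(O)C#C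
F5 | step 8 | 7-hydroxy-1,1-dimethyl-8,9-dimethylidene-2-oxaspiro[5.5]undec-4-en-3-one (spiro centre as in 19) | CC1(C)OC(=O)C=C[C@]12CCC(=C)C(=C)C2O
F6 | step 8 | 1,1-dimethyl-8,9-dimethylidene-2-oxaspiro[5.5]undec-4-ene-3,7-dione (spiro centre as in 19) | CC1(C)OC(=O)C=C[C@]12CCC(=C)C(=C)C2=O
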